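**Retrosynthetic overview**

- The target is traced back to a methoxy-p-quinone and then to 3,5,7,2',4',5'-hexamethoxyflavone. The 2',5'-dimethoxy pair of ring B is a masked hydroquinone, unmasked last by oxidative demethylation and reduction.
- Ring C (the pyranone) is the only ring built. It is closed at C4–C4a by intramolecular Friedel–Crafts acylation of (E)-3-(3,5-dimethoxyphenoxy)-2-methoxy-3-(2,4,5-trimethoxyphenyl)acrylic acid. Rings A and B are bought as arenes.
- The acid comes from its methyl ester, whose O1–C2 bond is made by palladium-catalysed coupling of an enol triflate with 3,5-dimethoxyphenol. The triflate comes from an α-methoxy β-keto ester, made by crossed Claisen acylation of methyl methoxyacetate with 2,4,5-trimethoxybenzoyl chloride (C2–C3).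
- Structural feature: ring A carries O1 at C8a and methoxy groups at C5 and C7, so it is a symmetric 3,5-dimethoxyphenoxy unit. Its two carbons ortho to O1 (the future C4a and C8) are equivalent and each lies ortho to one methoxy group and para to the other, so the C4 acyl carbon can only give the 5,7-pattern.

Key step: step 6

Remark on stereochemistry: the target is achiral. The keto ester of step 2 is racemic and its stereocentre is removed in step 3. The only stereochemical element carried forward is the E geometry of the acrylate (carboxyl cis to the aryloxy group), set in step 3 and expected to be retained in step 4.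

Remark on the O1–C2 bond: a catalysed coupling is used because the 2-methoxy group and the electron-rich aryl group make C3 of the acrylate a poor acceptor for uncatalysed addition–elimination.

**Route**

Step 1
Reactants: 1 2,4,5-trimethoxybenzoic acid
Product: 2 2,4,5-trimethoxybenzoyl chloride
Conditions: (COCl)2, cat. DMF, CH2Cl2, 0 °C → rt
Reagents that add atoms: oxalyl chloride, ClC(=O)C(=O)Cl
Why: Vilsmeier-catalysed conversion of a carboxylic acid into its acid chloride, to which the aryl methyl ethers are inert.

Step 2
Reactants: 2 2,4,5-trimethoxybenzoyl chloride; 3 methyl methoxyacetate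
Product: 5 methyl 2-methoxy-3-oxo-3-(2,4,5-trimethoxyphenyl)propanoate (racemic), via lithium enolate of methyl methoxyacetate 4 (not isolated)
Conditions: 3 (2.2 equiv), LiN(SiMe3)2 (2.2 equiv), THF, −78 °C; then 2, −78 → −40 °C; aq NH4Cl
Reagents that add atoms: none
Why: Crossed Claisen condensation (C-acylation of a lithium ester enolate by a non-enolisable aroyl chloride), with a second equivalent of enolate to absorb the more acidic product; the new stereocentre is formed racemic and is removed in step 3.

Step 3
Reactants: 5 methyl 2-methoxy-3-oxo-3-(2,4,5-trimethoxyphenyl)propanoate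
Product: 7 methyl (E)-2-methoxy-3-(2,4,5-trimethoxyphenyl)-3-(trifluoromethylsulfonyloxy)prop-2-enoate, via sodium enolate 6 (not isolated)
Conditions: NaH, Et2O, 0 °C; then (CF3SO2)2O, −20 → 0 °C
Reagents that add atoms: trifluoromethanesulfonic anhydride, FC(F)(F)S(=O)(=O)OS(=O)(=O)C(F)(F)F
Why: O-sulfonylation of a β-keto ester enolate (enol triflate formation); chelation of sodium between the enolate oxygen and the ester carbonyl should place the triflate cis to the ester, and with no hydrogen left at C2 or on the aryl-bearing carbon no allene or alkyne can form.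

Step 4
Reactants: 7 methyl (E)-2-methoxy-3-(2,4,5-trimethoxyphenyl)-3-(trifluoromethylsulfonyloxy)prop-2-enoate; 8 3,5-dimethoxyphenol
Product: 9 methyl (E)-3-(3,5-dimethoxyphenoxy)-2-methoxy-3-(2,4,5-trimethoxyphenyl)prop-2-enoate
Conditions: cat. Pd2(dba)3 (tris(dibenzylideneacetone)dipalladium, zerovalent palladium), 2-di-tert-butylphosphino-2',4',6'-triisopropylbiphenyl, K3PO4, toluene, 90 °C
Reagents that add atoms: none
Why: Palladium-catalysed C–O cross-coupling of an alkenyl triflate with a phenol (Buchwald–Hartwig-type etherification): oxidative addition of zerovalent palladium to the electron-poor enol triflate is fast and stereoretentive, the bulky biarylphosphine promotes C–O reductive elimination, and the weak, poorly soluble base keeps the phenoxide concentration low so that attack at sulfur is suppressed.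

Step 5
Reactants: 9 methyl (E)-3-(3,5-dimethoxyphenoxy)-2-methoxy-3-(2,4,5-trimethoxyphenyl)prop-2-enoate
Product: 11 (E)-3-(3,5-dimethoxyphenoxy)-2-methoxy-3-(2,4,5-trimethoxyphenyl)prop-2-enoic acid, via lithium carboxylate 10 (not isolated)
Conditions: LiOH, THF/MeOH/H2O, 40 °C; then 1 M HCl, 0 °C, to pH 3
Reagents that add atoms: lithium hydroxide, [Li+].[OH-]
Why: Ester saponification by acyl–oxygen cleavage; the 2-methoxy and 3-aryloxy groups deactivate the alkene as a Michael acceptor, so hydroxide should attack the ester carbonyl and leave the enol ether intact.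

Step 6
Reactants: 11 (E)-3-(3,5-dimethoxyphenoxy)-2-methoxy-3-(2,4,5-trimethoxyphenyl)prop-2-enoic acid
Product: 13 3,5,7-trimethoxy-2-(2,4,5-trimethoxyphenyl)-4H-chromen-4-one, via acyl methanesulfonate 12 (not isolated)
Conditions: P2O5 in CH3SO3H (7.7 wt %), 25 → 45 °C; then ice/H2O
Reagents that add atoms: none
Why: P2O5 in CH3SO3H converts the acid into its acyl methanesulfonate 12, which ionises towards the acylium ion; the acyl carbon (future C4) is attacked by the ring A carbon ortho to the ether oxygen (future C4a), and proton loss from the arenium ion restores aromaticity, an intramolecular Friedel–Crafts acylation. The closest known reaction is the acid-mediated cyclisation of 3-aryloxyacrylic and 3-aryloxycinnamic acids to chromones and flavones. Ring C is closed in a six-membered mode (6-exo-trig at the acyl carbon of 12, with O1–C2=C3 already in place), and no stereocentre is formed. The step needs site selectivity for ring A over ring B: the E geometry holds the acyl group next to the aryloxy group, and the two ortho carbons of ring A are equivalent and each activated by the ether oxygen, a para methoxy group and an ortho methoxy group, whereas attack at C6' of ring B would need the Z isomer and would give a strained indenone at a carbon activated by one methoxy group only. Should part of the acid isomerise, reversible protonation at C2 (an oxocarbenium ion stabilised by the aryloxy and trimethoxyphenyl groups) should return it to the productive E isomer. The temperature is held at or below 45 °C so that sulfonylation of the electron-rich rings and ether cleavage stay slow.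

Step 7
Reactants: 13 3,5,7-trimethoxy-2-(2,4,5-trimethoxyphenyl)-4H-chromen-4-one
Product: 14 2-methoxy-5-(3,5,7-trimethoxy-4-oxo-4H-chromen-2-yl)cyclohexa-2,5-diene-1,4-dione
Conditions: (NH4)2Ce(NO3)6 (2.5 equiv), MeCN/H2O, 0 °C
Reagents that add atoms: water, O
Why: Oxidative demethylation of a para-dimethoxyarene by tetravalent cerium: single-electron oxidation of ring B (the most electron-rich ring), ipso attack of water at C2' and C5' and loss of two molecules of methanol should give the p-quinone, while ring A (meta-dimethoxy, conjugated to the carbonyl) cannot form a quinone and the 4'-methoxy group stays as a vinylogous ester.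

Step 8
Reactants: 14 2-methoxy-5-(3,5,7-trimethoxy-4-oxo-4H-chromen-2-yl)cyclohexa-2,5-diene-1,4-dione
Product: 15 5-O-methyloxyayanin A, 2-(2,5-dihydroxy-4-methoxyphenyl)-3,5,7-trimethoxy-4H-chromen-4-one
Conditions: Na2S2O4, EtOAc/H2O, rt, argon
Reagents that add atoms: none
Why: Two-electron reduction of a p-quinone to its hydroquinone by dithionite, which does not reduce the chromone; the air-sensitive product is handled under argon with degassed solvents.

**Compound list**

1 | 2,4,5-trimethoxybenzoic acid | COc1cc(OC)c(C(=O)O)cc1OC | starting material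
2 | 2,4,5-trimethoxybenzoyl chloride | COc1cc(OC)c(C(=O)Cl)cc1OC | intermediate
3 | methyl methoxyacetate | COCC(=O)OC | starting material
4 | lithium enolate of methyl methoxyacetate (chelated geometry, O–Li cis to the 2-methoxy group) | CO/C=C(\O[Li])OC | intermediate
5 | methyl 2-methoxy-3-oxo-3-(2,4,5-trimethoxyphenyl)propanoate (racemic) | COC(=O)C(OC)C(=O)c1cc(OC)c(OC)cc1OC | intermediate
6 | sodium (E)-enolate of 5 (O–Na cis to the ester) | COC(=O)/C(OC)=C(\O[Na])c1cc(OC)c(OC)cc1OC | intermediate
7 | methyl (E)-2-methoxy-3-(2,4,5-trimethoxyphenyl)-3-(trifluoromethylsulfonyloxy)prop-2-enoate | COC(=O)/C(OC)=C(\OS(=O)(=O)C(F)(F)F)c1cc(OC)c(OC)cc1OC | intermediate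
8 | 3,5-dimethoxyphenol | COc1cc(O)cc(OC)c1 | starting material
9 | methyl (E)-3-(3,5-dimethoxyphenoxy)-2-methoxy-3-(2,4,5-trimethoxyphenyl)prop-2-enoate | COC(=O)/C(OC)=C(\Oc1cc(OC)cc(OC)c1)c1cc(OC)c(OC)cc1OC | intermediate
10 | lithium (E)-3-(3,5-dimethoxyphenoxy)-2-methoxy-3-(2,4,5-trimethoxyphenyl)prop-2-enoate | [Li+].[O-]C(=O)/C(OC)=C(\Oc1cc(OC)cc(OC)c1)c1cc(OC)c(OC)cc1OC | intermediate
11 | (E)-3-(3,5-dimethoxyphenoxy)-2-methoxy-3-(2,4,5-trimethoxyphenyl)prop-2-enoic acid | OC(=O)/C(OC)=C(\Oc1cc(OC)cc(OC)c1)c1cc(OC)c(OC)cc1OC | intermediate
12 | (E)-3-(3,5-dimethoxyphenoxy)-2-methoxy-3-(2,4,5-trimethoxyphenyl)prop-2-enoic methanesulfonic anhydride | CS(=O)(=O)OC(=O)/C(OC)=C(\Oc1cc(OC)cc(OC)c1)c1cc(OC)c(OC)cc1OC | intermediate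
13 | 3,5,7-trimethoxy-2-(2,4,5-trimethoxyphenyl)-4H-chromen-4-one | COc1cc(OC)c2c(=O)c(OC)c(-c3cc(OC)c(OC)cc3OC)oc2c1 | intermediate
14 | 2-methoxy-5-(3,5,7-trimethoxy-4-oxo-4H-chromen-2-yl)cyclohexa-2,5-diene-1,4-dione | COc1cc(OC)c2c(=O)c(OC)c(C3=CC(=O)C(OC)=CC3=O)oc2c1 | intermediate
15 | 5-O-methyloxyayanin A, 2-(2,5-dihydroxy-4-methoxyphenyl)-3,5,7-trimethoxy-4H-chromen-4-one | COc1cc(OC)c2c(=O)c(OC)c(-c3cc(O)c(OC)cc3O)oc2c1 | target

**Step count**

Total steps: 8. Longest linear sequence: 8 steps (1 → 15).

**Steps most likely to fail**

1. Step 4 (C–O coupling). The triflyl group may be transferred from the enol oxygen to phenoxide (S–O cleavage), and C–O reductive elimination at the congested tetrasubstituted alkenylpalladium may be slow, so the triflate could revert to the keto ester. The fallback sets out from keto ester 5 and comes back at ester 9. Keto ester 5 would be treated with preformed Ph3PBr2 and Et3N (MeCN, 0 → 40 °C) to give methyl (E)-3-bromo-2-methoxy-3-(2,4,5-trimethoxyphenyl)prop-2-enoate F1 (bromine cis to the ester; the geometric isomers would be separated if both form). F1 would then be joined to phenol 8 by an Ullmann-type vinylation (CuI, monovalent copper, N,N-dimethylglycine, Cs2CO3, dioxane, 90 °C). This electrophile has no sulfonyl group to lose, and base-mediated addition–elimination leads to the same ester 9.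

2. Step 6 (key ring closure). The reagent may C-sulfonylate the electron-rich rings, the strong acid may cleave the aryl enol ether, or acylation may take place on ring B after isomerisation. The fallback sets out from phenol 8 and acid chloride 2 and comes back at chromone 13; it closes ring C at O1–C2 instead. Phenol 8 would be O-acylated with methoxyacetyl chloride (Et3N, CH2Cl2) to 3,5-dimethoxyphenyl methoxyacetate F2. A Fries rearrangement (BF3·OEt2, 80 °C) would move the acyl group to the carbon ortho to the hydroxyl and para to a methoxy group, giving 1-(2-hydroxy-4,6-dimethoxyphenyl)-2-methoxyethan-1-one F3. Deprotonation of F3 with LiN(SiMe3)2 (3 equiv, THF, −78 °C) and C-acylation with acid chloride 2 (Baker–Venkataraman-type) would give 1-(2-hydroxy-4,6-dimethoxyphenyl)-2-methoxy-3-(2,4,5-trimethoxyphenyl)propane-1,3-dione F4 (racemic). Cyclodehydration (cat. H2SO4, AcOH, 90 °C) would then deliver chromone 13.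

3. Step 7 (oxidative demethylation). The oxidation may not stop cleanly at the p-quinone: ortho-quinone formation through the 4',5'-dimethoxy pair, oxidative coupling, or nitrate-derived side reactions could compete. The fallback sets out from chromone 13 and comes back at quinone 14. Anodic oxidation of 13 (carbon anode, undivided cell, 1% KOH in MeOH, 0 °C, constant current) should give the quinone bis(dimethyl ketal) 3,5,7-trimethoxy-2-(3,3,4,6,6-pentamethoxycyclohexa-1,4-dien-1-yl)-4H-chromen-4-one F5 without a metal oxidant or nitrate. Hydrolysis of F5 (dilute HCl, acetone/H2O, rt) would release quinone 14, which is reduced as in step 8.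

**Further compounds**

F1 | step 4 | methyl (E)-3-bromo-2-methoxy-3-(2,4,5-trimethoxyphenyl)prop-2-enoate | COC(=O)/C(OC)=C(\Br)c1cc(OC)c(OC)cc1OC
F2 | step 6 | 3,5-dimethoxyphenyl methoxyacetate | COCC(=O)Oc1cc(OC)cc(OC)c1
F3 | step 6 | 1-(2-hydroxy-4,6-dimethoxyphenyl)-2-methoxyethan-1-one | COCC(=O)c1c(O)cc(OC)cc1OC
F4 | step 6 | 1-(2-hydroxy-4,6-dimethoxyphenyl)-2-methoxy-3-(2,4,5-trimethoxyphenyl)propane-1,3-dione (racemic) | COC(C(=O)c1c(O)cc(OC)cc1OC)C(=O)c1cc(OC)c(OC)cc1OC
F5 | step 7 | 3,5,7-trimethoxy-2-(3,3,4,6,6-pentamethoxycyclohexa-1,4-dien-1-yl)-4H-chromen-4-one | COc1cc(OC)c2c(=O)c(OC)c(C3=CC(OC)(OC)C(OC)=CC3(OC)OC)oc2c1
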